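## The problem

Locants used throughout: chroman 1 is O1, C2, C3, C4 fused to phenol ring A through C4a and C8a; ring B is the aryl group on C3; ring D (D1–D6) is the central ring, bonded to C4 through D1; chroman 2 carries primed locants and is bonded through C3' to D6.

- The target 34 is a dimer of two 3-arylchromans in which ring D is at once the C4 substituent of chroman 1 and the C3' aryl group of chroman 2.
- Ring D is therefore a 1,2,3,5-tetrasubstituted resorcinol: D1 is flanked by the D2 methoxy group and by the chroman on D6, and two oxygens of the same ring must end up different (OMe at D2, OH at D4).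
- There are three stereocentres: the trans pair C3 (R) and C4 (S), and C3' (R). C3' is linked to C4 only through the D1–D6 edge of ring D and two rotatable aryl–carbon bonds, so it can neither direct the pair nor be directed by it and must be set on its own.
- Within the pair, C3 can be tied thermodynamically to C4, but only while C2 is a carbonyl group and C3–H is acidic.
- Four phenols must stay masked beside three methyl ethers that remain. The free polyphenol is easily oxidised, and any C4 carbinol or C4 leaving group between two electron-rich rings ionises with traces of acid.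
- The enabling feature is that C4 sits on C4a, ortho to the ring A oxygen O1 on C8a. Ring A with C4 is a latent ortho-quinone methide, an oxadiene O1=C8a–C4a=C4, which can take up C3 and C2 of a ring B arylacetic acid as an enolate and so form C3–C4 and O1–C2 in one operation.

## Retrosynthesis

**34 from 33 (four O–benzyl bonds).** All four phenols are carried as benzyl ethers, so one hydrogenolysis at the end frees them without touching the methyl ethers or the chroman C–O bonds. Silyl or acetal groups would not survive the organolithium, hydride and acid steps as uniformly.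

**33 from 32 from 31 (O1–C2, redox adjustment).** The pyran ring is opened at O1–C2 and C2 is raised to the acid oxidation level. Lactone 31 is preferred over a direct chroman-forming step because only the lactone has an acidic C3–H, which gives the thermodynamic handle for the trans pair. The forward steps are a hydride reduction to phenol diol 32 and a Mitsunobu closure at a primary carbon.

**31 from 28 and 25 (C3–C4 and O1–C2, the key cut).** Both stereocentres lie on the C3–C4 bond, so cutting it together with the acyl O1–C2 bond removes the whole stereochemical problem of chroman 1 in one step. The neighbouring cuts are weaker: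
- C4–D1 (conjugate addition of a ring D aryl metal to a 3-arylcoumarin) asks a di-ortho-substituted nucleophile to attack a trisubstituted acceptor.
- C3–B1 (α-arylation of a 4-aryl lactone) sets one centre only.

The precursors are the achiral-at-C4 carbinol 28 and the simple activated ester 25. The forward reaction must release the quinone methide 30 under conditions that tolerate a chiral ammonium enolate, and must control the face of C4.

**28 from 19 and 2 (C4–D1).** The carbinol is cut between C4 and D1 into aryl bromide 19 and salicylaldehyde 2. The aldehyde carries the ring A oxygen pattern in its only robustly accessible form, selective 4-O-benzylation of 1. The forward reaction is a bromine–lithium exchange and 1,2-addition, and no stereocontrol is needed because C4 becomes sp2 again.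

**19 from 18, 17, 16, and from 14 and 5 (O1'–C2' and C3'–C4').** Chroman 2 is opened at O1'–C2' (Mitsunobu closure of phenol alcohol 18) and then cut at C3'–C4'. This cut lets the isolated centre C3' be set by an auxiliary-controlled enolate benzylation of imide 14 with bromide 5. A catalytic hydrogenation of a chromene would be the alternative, but the enolate route uses the arylacetic acid directly and gives a predictable configuration. The aryl bromide has no ortho hydrogen, so it survives the enolate chemistry.

**14 from 12, 9, 8, 7 and 6 (ring D pattern).** The substitution pattern of ring D is reduced to the symmetric diol 6.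
- One hydroxyl is benzylated (7), the other is acetylated (8).
- The acetate makes the benzyloxy group the only strong director, so bromination goes para to it, to the future D1 (9).
- Exchange of acetate for methyl and saponification give acid 12.

Direct bromination of a benzyl/methyl diether would not distinguish D1 from D5.

**5 and 2 from 1; 25 from 20.** Both ring A building blocks come from aldehyde 1 through 2. Silylation, reduction and bromination (3, 4) give 5, whose silyl ether is orthogonal to benzyl. Ester 25 comes from aldehyde 20 by benzylation (21), one-carbon homologation to nitrile 23, hydrolysis to acid 24 and esterification.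

## Roads not taken

**Alternative 1: ring D by Diels–Alder benzannulation.**
- *Cut:* D1–D2 and D5–D6, so ring D is made last from ynone A1 and ketene acetal diene A2. In A1 the future C4 carbonyl on ring A and C3' of a finished chroman 2 flank the triple bond.
- *Forward step:* the methylene terminus of A2 adds to the alkyne carbon β to the ketone (future D6) and the acetal carbon bonds to D1. Loss of methanol and of the silyl group aromatises the adduct to benzophenone A3, with D2 methoxy and D4 hydroxyl.
- *Merits:* the 1,2,3,5 pattern of ring D follows from the polarity of the partners without regiochemical doubt. D4 arrives as a free phenol already distinguished from D2. No di-ortho-substituted aryl metal has to be added to a carbonyl group.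
- *Where it is better:* in all three of these respects. The chosen plan needs a statistical mono-benzylation, an acetate-directed bromination (steps 5 to 8) and a hindered aryllithium addition (step 18) for the same result. What the chosen plan sets against this is that those steps are ordinary aromatic chemistry starting from 6.
- *Weak points:* A3 contains no new heterocyclic ring and no new stereocentre. C4 emerges as a hindered diaryl ketone, from which the trans C3/C4 pair still has to be made, in practice through a carbinol like 28 and the same annulation. In A1 the C3' hydrogen is propargylic and γ to the ynone carbonyl, so heat or base can move it through the allenyl ketone and erode the only stereocentre present. An enantiopure 3-ethynylchroman is also harder to reach than bromide 19.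
- *Comparison:* similar length, less stereochemical security, and it replaces only the front half of the route.

**Alternative 2: aryne insertion at ring D.**
- *Cut:* D1–C4 and D6–C3' together, with ring D left intact.
- *Forward step:* CsF releases the aryne from silyl triflate A4. The enolate carbon of ring A β-keto ester A5 adds at the aryne carbon remote from the methoxy group (D6), the aryl anion at D1 attacks the ketone, and fragmentation moves the aroyl group to D1, giving keto ester A6.
- *Merits:* one step joins ring A to ring D and installs the acetate arm for chroman 2, with regiochemistry set by the aryne methoxy group and without an organolithium at D1.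
- *Where it is better:* in convergence at this point.
- *Weak points:* no ring of the target and no stereocentre is formed. Chroman 2 would then have to be built by enolate benzylation of an arylacetate that sits ortho to an electrophilic diaryl ketone. Reduction of that ketone leads first to a lactone with the neighbouring ester, not to a free carbinol. A4 needs its own multi-step synthesis and faces the same question of which ring position is functionalised as the bromination of 8.
- *Comparison:* the chosen plan builds chroman 2 before any carbon at the C4 oxidation level is present, so the two tasks do not interfere. Alternative 2 is shorter up to the ring A–ring D union but longer and less clean after it.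

**Alternative 3: ring B by Dötz benzannulation.**
- *Cut:* B1–B2, B2–B3 and B5–B6, so ring B is made last.
- *Forward step:* the zerovalent chromium carbene A7 reacts with the terminal alkyne of 3-ethynylchroman A8. Alkyne insertion, CO insertion and ring closure of the vinylketene give A9, the tribenzyl ether of the target with the free B2 hydroxyl and both methoxy groups in place.
- *Merits:* the regiochemistry of ring B is reliable (the larger alkyne substituent ends ortho to the new phenol), ring B needs no protecting group, and A9 is one hydrogenolysis from 34.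
- *Where it is better:* in these respects. The chosen plan needs four steps to ester 25 and a fourth benzyl group.
- *Weak points:* A8 must already contain both chromans and all three stereocentres. The trans C3/C4 problem is only moved to an ethynyl-substituted chroman, where C3 is no longer acidic and no thermodynamic handle exists. Stoichiometric chromium is used on the most advanced intermediate. The α-methoxyvinyl carbene complex is sensitive, and hindered alkynes favour furan, indene and cyclobutenone by-products.
- *Comparison:* the chosen plan spends its key step where the difficulty lies, on C3–C4.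

Key step: step 19

Assumption: the sense of induction of HyperBTM is taken from the accepted model of isothiourea-bound Z-enolates (attack anti to the C2 phenyl group); rotamers about the hindered C4–D1 bond are assumed to interconvert and are not counted as stereoisomers.

## Route

Step 1
Reactants: 1 2,4-dihydroxybenzaldehyde
Product: 2 4-(benzyloxy)-2-hydroxybenzaldehyde
Conditions: BnBr, NaHCO3, KI (cat.), MeCN, 80 °C
Reagents that add atoms: benzyl bromide, BrCc1ccccc1
Why: Williamson etherification; the 2-hydroxyl is hydrogen-bonded to the formyl oxygen and is not alkylated under the weak base, so only the 4-hydroxyl reacts.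

Step 2
Reactants: 2 4-(benzyloxy)-2-hydroxybenzaldehyde
Product: 3 4-(benzyloxy)-2-[(tert-butyldimethylsilyl)oxy]benzaldehyde
Conditions: TBSCl, imidazole, DMF, rt
Reagents that add atoms: tert-butyldimethylsilyl chloride, C[Si](C)(Cl)C(C)(C)C
Why: Standard silylation of a phenol; the silyl ether is orthogonal to the benzyl ethers and masks the future O1' until the ring closure of chroman 2.

Step 3
Reactants: 3 4-(benzyloxy)-2-[(tert-butyldimethylsilyl)oxy]benzaldehyde
Product: 4 {4-(benzyloxy)-2-[(tert-butyldimethylsilyl)oxy]phenyl}methanol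
Conditions: NaBH4, THF/EtOH, 0 °C
Reagents that add atoms: none
Why: Borohydride reduction of the aldehyde; low temperature and a short reaction time keep the aryl silyl ether in place.

Step 4
Reactants: 4 {4-(benzyloxy)-2-[(tert-butyldimethylsilyl)oxy]phenyl}methanol
Product: 5 4-(benzyloxy)-1-(bromomethyl)-2-[(tert-butyldimethylsilyl)oxy]benzene
Conditions: CBr4, PPh3, CH2Cl2, 0 °C; used crude
Reagents that add atoms: carbon tetrabromide, BrC(Br)(Br)Br
Why: Appel bromination under nearly neutral conditions; the electron-rich benzylic bromide is taken on at once without chromatography.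

Step 5
Reactants: 6 methyl 2-(3,5-dihydroxyphenyl)acetate
Product: 7 methyl 2-[3-(benzyloxy)-5-hydroxyphenyl]acetate
Conditions: BnBr (0.9 equiv), K2CO3, acetone, 56 °C
Reagents that add atoms: benzyl bromide, BrCc1ccccc1
Why: Williamson etherification of a symmetric resorcinol with a deficiency of benzyl bromide; the mono ether should be the main product and is separated from the bis ether and from recovered 6, which is recycled.

Step 6
Reactants: 7 methyl 2-[3-(benzyloxy)-5-hydroxyphenyl]acetate
Product: 8 methyl 2-[3-acetoxy-5-(benzyloxy)phenyl]acetate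
Conditions: Ac2O, pyridine, DMAP (cat.), CH2Cl2, rt
Reagents that add atoms: acetic anhydride, CC(=O)OC(C)=O
Why: Acylation of the phenol; the acetate turns the future D2 oxygen into a weak donor for the next step.

Step 7
Reactants: 8 methyl 2-[3-acetoxy-5-(benzyloxy)phenyl]acetate
Product: 9 methyl 2-[3-acetoxy-5-(benzyloxy)-2-bromophenyl]acetate
Conditions: NBS, MeCN, 0 °C → rt, dark
Reagents that add atoms: N-bromosuccinimide, O=C1CCC(=O)N1Br
Why: Electrophilic aromatic bromination directed by the only strong donor: attack para to the benzyloxy group, between the acetate and the side chain, places bromine on the future D1, as in the para-to-ether bromination of 3-alkoxyphenyl esters.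

Step 8
Reactants: 9 methyl 2-[3-acetoxy-5-(benzyloxy)-2-bromophenyl]acetate
Product: 12 2-[5-(benzyloxy)-2-bromo-3-methoxyphenyl]acetic acid, via bromophenol ester 10 (not isolated), via methyl ether ester 11 (not isolated)
Conditions: K2CO3, MeOH, rt; MeI, 40 °C; then 2 M aq NaOH, 50 °C; HCl to pH 2
Reagents that add atoms: iodomethane, CI; sodium hydroxide, [Na+].[OH-]
Why: Methanolysis of the aryl acetate (exchange at the methyl ester is degenerate), Williamson methylation of the phenoxide and saponification run in one flask; K2CO3 is too weak to enolise the arylacetate.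

Step 9
Reactants: 12 2-[5-(benzyloxy)-2-bromo-3-methoxyphenyl]acetic acid
Product: 14 (R)-4-benzyl-3-{2-[5-(benzyloxy)-2-bromo-3-methoxyphenyl]acetyl}oxazolidin-2-one, via mixed pivalic anhydride 13 (not isolated)
Conditions: PivCl, Et3N, THF, −20 °C; then LiCl, (R)-4-benzyl-2-oxazolidinone, −20 °C → rt
Reagents that add atoms: (R)-4-benzyl-2-oxazolidinone, O=C1N[C@H](Cc2ccccc2)CO1
Why: N-acylation of the oxazolidinone through the mixed anhydride with LiCl/Et3N activation, the standard entry to arylacetyl imides.

Step 10
Reactants: 14 (R)-4-benzyl-3-{2-[5-(benzyloxy)-2-bromo-3-methoxyphenyl]acetyl}oxazolidin-2-one and 5 4-(benzyloxy)-1-(bromomethyl)-2-[(tert-butyldimethylsilyl)oxy]benzene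
Product: 16 (R)-4-benzyl-3-{(R)-3-{4-(benzyloxy)-2-[(tert-butyldimethylsilyl)oxy]phenyl}-2-[5-(benzyloxy)-2-bromo-3-methoxyphenyl]propanoyl}oxazolidin-2-one, via sodium Z-enolate 15 (not isolated)
Conditions: NaN(SiMe3)2, THF, −78 °C; then 5, −78 → −40 °C; AcOH quench at −78 °C
Reagents that add atoms: none
Why: Evans alkylation: the chelated Z-enolate is attacked by the benzylic bromide on the face opposite the auxiliary benzyl group, which for the (R)-auxiliary gives R at the future C3'. The aryl bromide has no ortho hydrogen and cannot eliminate to an aryne, and the cold acidic quench prevents epimerisation of the acidic α-aryl imide.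

Step 11
Reactants: 16 (R)-4-benzyl-3-{(R)-3-{4-(benzyloxy)-2-[(tert-butyldimethylsilyl)oxy]phenyl}-2-[5-(benzyloxy)-2-bromo-3-methoxyphenyl]propanoyl}oxazolidin-2-one
Product: 17 (R)-3-{4-(benzyloxy)-2-[(tert-butyldimethylsilyl)oxy]phenyl}-2-[5-(benzyloxy)-2-bromo-3-methoxyphenyl]propan-1-ol
Conditions: LiBH4, H2O (1 equiv), Et2O/THF, 0 °C
Reagents that add atoms: none
Why: Reductive removal of the auxiliary with lithium borohydride gives the primary alcohol without touching the stereocentre; the oxazolidinone is recovered.

Step 12
Reactants: 17 (R)-3-{4-(benzyloxy)-2-[(tert-butyldimethylsilyl)oxy]phenyl}-2-[5-(benzyloxy)-2-bromo-3-methoxyphenyl]propan-1-ol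
Product: 18 5-(benzyloxy)-2-{(R)-2-[5-(benzyloxy)-2-bromo-3-methoxyphenyl]-3-hydroxypropyl}phenol
Conditions: Bu4NF, AcOH, THF, 0 °C
Reagents that add atoms: none
Why: Fluoride cleavage of the aryl silyl ether, buffered with acetic acid; benzyl ethers and the aryl bromide are inert.

Step 13
Reactants: 18 5-(benzyloxy)-2-{(R)-2-[5-(benzyloxy)-2-bromo-3-methoxyphenyl]-3-hydroxypropyl}phenol
Product: 19 (R)-7-(benzyloxy)-3-[5-(benzyloxy)-2-bromo-3-methoxyphenyl]chromane
Conditions: PPh3, DIAD, THF, 0 °C → rt
Reagents that add atoms: none
Why: Intramolecular Mitsunobu etherification (6-exo-tet) of the phenol with the primary alcohol closes the pyran ring of chroman 2 at O1'–C2'; the stereocentre is not at the reacting carbon.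

Step 14
Reactants: 20 2-hydroxy-4,5-dimethoxybenzaldehyde
Product: 21 2-(benzyloxy)-4,5-dimethoxybenzaldehyde
Conditions: BnBr, K2CO3, DMF, 60 °C
Reagents that add atoms: benzyl bromide, BrCc1ccccc1
Why: Williamson etherification of the chelated phenol under standard forcing conditions.

Step 15
Reactants: 21 2-(benzyloxy)-4,5-dimethoxybenzaldehyde
Product: 23 2-[2-(benzyloxy)-4,5-dimethoxyphenyl]acetonitrile, via vinyl formamide 22 (not isolated)
Conditions: TosMIC, t-BuOK, DME, −40 °C; then MeOH, 65 °C
Reagents that add atoms: p-toluenesulfonylmethyl isocyanide (TosMIC), Cc1ccc(cc1)S(=O)(=O)C[N+]#[C-]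
Why: Van Leusen reductive cyanation: TosMIC adds to the aldehyde, and the resulting N-(1-tosylvinyl)formamide is deformylated by methoxide and loses sulfinate to give the homologous nitrile.

Step 16
Reactants: 23 2-[2-(benzyloxy)-4,5-dimethoxyphenyl]acetonitrile
Product: 24 2-[2-(benzyloxy)-4,5-dimethoxyphenyl]acetic acid
Conditions: KOH, EtOH/H2O, 90 °C; then HCl
Reagents that add atoms: potassium hydroxide, [K+].[OH-]; water, O
Why: Alkaline hydrolysis of the nitrile; aryl benzyl and methyl ethers are stable to hydroxide.

Step 17
Reactants: 24 2-[2-(benzyloxy)-4,5-dimethoxyphenyl]acetic acid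
Product: 25 4-nitrophenyl 2-[2-(benzyloxy)-4,5-dimethoxyphenyl]acetate
Conditions: 4-nitrophenol, EDC·HCl, DMAP (cat.), CH2Cl2, 0 °C → rt
Reagents that add atoms: 4-nitrophenol, Oc1ccc(cc1)[N+](=O)[O-]
Why: Carbodiimide (Steglich-type) esterification gives the activated aryl ester needed for acyl transfer to the isothiourea.

Step 18
Reactants: 19 (R)-7-(benzyloxy)-3-[5-(benzyloxy)-2-bromo-3-methoxyphenyl]chromane and 2 4-(benzyloxy)-2-hydroxybenzaldehyde
Product: 28 {4-(benzyloxy)-2-methoxy-6-[(R)-7-(benzyloxy)chroman-3-yl]phenyl}[4-(benzyloxy)-2-hydroxyphenyl]methanol (both epimers at the carbinol carbon), via aryllithium 26 (not isolated), via sodium phenoxide 27 (not isolated)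
Conditions: 19, n-BuLi, THF, −78 °C; then 27 (from 2 and NaH, THF, 0 °C), −78 → −20 °C; aq NH4Cl; Et3N-deactivated silica
Reagents that add atoms: none
Why: Bromine–lithium exchange is fast at −78 °C and the ortho methoxy group stabilises the aryllithium, which then adds 1,2 to the aldehyde whose phenol has been deprotonated beforehand. The configuration of the new carbinol carbon does not matter because C4 becomes sp2 in the next step.

Step 19
Reactants: 28 {4-(benzyloxy)-2-methoxy-6-[(R)-7-(benzyloxy)chroman-3-yl]phenyl}[4-(benzyloxy)-2-hydroxyphenyl]methanol and 25 4-nitrophenyl 2-[2-(benzyloxy)-4,5-dimethoxyphenyl]acetate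
Product: 31 (3R,4S)-7-(benzyloxy)-3-[2-(benzyloxy)-4,5-dimethoxyphenyl]-4-{4-(benzyloxy)-2-methoxy-6-[(R)-7-(benzyloxy)chroman-3-yl]phenyl}chroman-2-one, via sulfone 29 (not isolated), via ortho-quinone methide 30 (not isolated)
Conditions: p-TolSO2H, 4 Å MS, CH2Cl2, rt; then 25, HyperBTM (20 mol %) of the handedness that delivers 31, i-Pr2NEt, CH2Cl2, 0 °C → rt; then DBU (cat.), rt
Reagents that add atoms: none
Why: p-Toluenesulfinic acid converts the acid-labile carbinol into sulfone 29, from which i-Pr2NEt releases ortho-quinone methide 30 by 1,4-elimination of sulfinate, while the isothiourea is acylated by 25 and deprotonated to the Z-ammonium enolate held planar by its O···S contact. The enolate carbon (C3) adds to the methide carbon (C4) in a Michael step that re-aromatises ring A, and the freed C8a phenoxide attacks the acyl ammonium carbonyl (6-exo-trig acyl substitution), closing the lactone ring O1–C2–C3–C4–C4a–C8a and releasing the catalyst, with 4-nitrophenoxide as the other leaving group. The closest known reaction type is the enantioselective formal [4+2] annulation of ortho-quinone methides generated in situ with azolium or ammonium enolates of activated arylacetic esters, which gives 3,4-disubstituted dihydrocoumarins. C3 is set by the catalyst: the C2 phenyl group of the chosen HyperBTM enantiomer shields one face of the enolate and the open face leads to 3R. C4 is set by the relative topicity of the Michael step, expected anti as in related Michael addition–lactonisations, with the E-configured methide keeping ring D away from the enolate aryl group. The selectivity the step needs is the face of C4, because the closing DBU treatment equilibrates only the acidic C3 and so converts any cis lactone into the trans isomer belonging to its C4 configuration. The fixed C3' centre makes the unwanted (3S,4R,3'R) lactone a diastereomer of 31, removable by chromatography. The substrate helps in two ways: the C7 benzyloxy group para to C4a stabilises the methide enough for release by a mild amine base, and ring D, twisted out of plane by its two ortho groups, can turn its small methoxy side toward the incoming enolate.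

Step 20
Reactants: 31 (3R,4S)-7-(benzyloxy)-3-[2-(benzyloxy)-4,5-dimethoxyphenyl]-4-{4-(benzyloxy)-2-methoxy-6-[(R)-7-(benzyloxy)chroman-3-yl]phenyl}chroman-2-one
Product: 32 (2R,3S)-3-[4-(benzyloxy)-2-hydroxyphenyl]-2-[2-(benzyloxy)-4,5-dimethoxyphenyl]-3-{4-(benzyloxy)-2-methoxy-6-[(R)-7-(benzyloxy)chroman-3-yl]phenyl}propan-1-ol
Conditions: LiAlH4, THF, 0 °C; Rochelle salt work-up
Reagents that add atoms: none
Why: Hydride reduction of the aryl lactone gives the primary alcohol and the ring A phenol; C3 is already in its thermodynamic trans arrangement and is no longer acidic afterwards.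

Step 21
Reactants: 32 (2R,3S)-3-[4-(benzyloxy)-2-hydroxyphenyl]-2-[2-(benzyloxy)-4,5-dimethoxyphenyl]-3-{4-(benzyloxy)-2-methoxy-6-[(R)-7-(benzyloxy)chroman-3-yl]phenyl}propan-1-ol
Product: 33 (3R,4S)-7-(benzyloxy)-3-[2-(benzyloxy)-4,5-dimethoxyphenyl]-4-{4-(benzyloxy)-2-methoxy-6-[(R)-7-(benzyloxy)chroman-3-yl]phenyl}chromane
Conditions: PPh3, DIAD, THF, 0 °C → rt
Reagents that add atoms: none
Why: Intramolecular Mitsunobu etherification (6-exo-tet) at the primary C2 re-forms O1–C2 at the chroman oxidation level; the ring A phenol is the only free phenol and neither stereocentre is at the reacting carbon.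

Step 22
Reactants: 33 (3R,4S)-7-(benzyloxy)-3-[2-(benzyloxy)-4,5-dimethoxyphenyl]-4-{4-(benzyloxy)-2-methoxy-6-[(R)-7-(benzyloxy)chroman-3-yl]phenyl}chromane
Product: 34 (3R,4S)-3-(2-hydroxy-4,5-dimethoxyphenyl)-4-{4-hydroxy-2-methoxy-6-[(R)-7-hydroxychroman-3-yl]phenyl}chroman-7-ol
Conditions: H2 (1 atm), Pd/C, EtOAc/MeOH, rt; work-up under argon
Reagents that add atoms: none
Why: Hydrogenolysis of the four aryl benzyl ethers over palladium on carbon; aryl methyl ethers, the chroman C–O bonds (not benzylic at carbon) and the three stereocentres are not affected.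

## Compound list

1 | 2,4-dihydroxybenzaldehyde | O=Cc1ccc(O)cc1O | starting material
2 | 4-(benzyloxy)-2-hydroxybenzaldehyde | O=Cc1ccc(OCc2ccccc2)cc1O | intermediate
3 | 4-(benzyloxy)-2-[(tert-butyldimethylsilyl)oxy]benzaldehyde | O=Cc1ccc(OCc2ccccc2)cc1O[Si](C)(C)C(C)(C)C | intermediate
4 | {4-(benzyloxy)-2-[(tert-butyldimethylsilyl)oxy]phenyl}methanol | OCc1ccc(OCc2ccccc2)cc1O[Si](C)(C)C(C)(C)C | intermediate
5 | 4-(benzyloxy)-1-(bromomethyl)-2-[(tert-butyldimethylsilyl)oxy]benzene | BrCc1ccc(OCc2ccccc2)cc1O[Si](C)(C)C(C)(C)C | intermediate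
6 | methyl 2-(3,5-dihydroxyphenyl)acetate | COC(=O)Cc1cc(O)cc(O)c1 | starting material
7 | methyl 2-[3-(benzyloxy)-5-hydroxyphenyl]acetate | COC(=O)Cc1cc(O)cc(OCc2ccccc2)c1 | intermediate
8 | methyl 2-[3-acetoxy-5-(benzyloxy)phenyl]acetate | COC(=O)Cc1cc(OC(C)=O)cc(OCc2ccccc2)c1 | intermediate
9 | methyl 2-[3-acetoxy-5-(benzyloxy)-2-bromophenyl]acetate | COC(=O)Cc1cc(OCc2ccccc2)cc(OC(C)=O)c1Br | intermediate
10 | methyl 2-[5-(benzyloxy)-2-bromo-3-hydroxyphenyl]acetate | COC(=O)Cc1cc(OCc2ccccc2)cc(O)c1Br | intermediate (not isolated)
11 | methyl 2-[5-(benzyloxy)-2-bromo-3-methoxyphenyl]acetate | COC(=O)Cc1cc(OCc2ccccc2)cc(OC)c1Br | intermediate (not isolated)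
12 | 2-[5-(benzyloxy)-2-bromo-3-methoxyphenyl]acetic acid | OC(=O)Cc1cc(OCc2ccccc2)cc(OC)c1Br | intermediate
13 | 2-[5-(benzyloxy)-2-bromo-3-methoxyphenyl]acetic pivalic anhydride | CC(C)(C)C(=O)OC(=O)Cc1cc(OCc2ccccc2)cc(OC)c1Br | intermediate (not isolated)
14 | (R)-4-benzyl-3-{2-[5-(benzyloxy)-2-bromo-3-methoxyphenyl]acetyl}oxazolidin-2-one | O=C(Cc1cc(OCc2ccccc2)cc(OC)c1Br)N1C(=O)OC[C@H]1Cc1ccccc1 | intermediate
15 | sodium (Z)-enolate of 14 | [Na+].[O-]/C(=C\c1cc(OCc2ccccc2)cc(OC)c1Br)N1C(=O)OC[C@H]1Cc1ccccc1 | intermediate (not isolated)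
16 | (R)-4-benzyl-3-{(R)-3-{4-(benzyloxy)-2-[(tert-butyldimethylsilyl)oxy]phenyl}-2-[5-(benzyloxy)-2-bromo-3-methoxyphenyl]propanoyl}oxazolidin-2-one | O=C([C@H](Cc1ccc(OCc2ccccc2)cc1O[Si](C)(C)C(C)(C)C)c1cc(OCc2ccccc2)cc(OC)c1Br)N1C(=O)OC[C@H]1Cc1ccccc1 | intermediate
17 | (R)-3-{4-(benzyloxy)-2-[(tert-butyldimethylsilyl)oxy]phenyl}-2-[5-(benzyloxy)-2-bromo-3-methoxyphenyl]propan-1-ol | OC[C@H](Cc1ccc(OCc2ccccc2)cc1O[Si](C)(C)C(C)(C)C)c1cc(OCc2ccccc2)cc(OC)c1Br | intermediate
18 | 5-(benzyloxy)-2-{(R)-2-[5-(benzyloxy)-2-bromo-3-methoxyphenyl]-3-hydroxypropyl}phenol | OC[C@H](Cc1ccc(OCc2ccccc2)cc1O)c1cc(OCc2ccccc2)cc(OC)c1Br | intermediate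
19 | (R)-7-(benzyloxy)-3-[5-(benzyloxy)-2-bromo-3-methoxyphenyl]chromane | COc1cc(OCc2ccccc2)cc([C@@H]2COc3cc(OCc4ccccc4)ccc3C2)c1Br | intermediate
20 | 2-hydroxy-4,5-dimethoxybenzaldehyde | COc1cc(O)c(C=O)cc1OC | starting material
21 | 2-(benzyloxy)-4,5-dimethoxybenzaldehyde | COc1cc(OCc2ccccc2)c(C=O)cc1OC | intermediate
22 | N-{2-[2-(benzyloxy)-4,5-dimethoxyphenyl]-1-tosylvinyl}formamide | COc1cc(OCc2ccccc2)c(C=C(NC=O)S(=O)(=O)c2ccc(C)cc2)cc1OC | intermediate (not isolated)
23 | 2-[2-(benzyloxy)-4,5-dimethoxyphenyl]acetonitrile | COc1cc(OCc2ccccc2)c(CC#N)cc1OC | intermediate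
24 | 2-[2-(benzyloxy)-4,5-dimethoxyphenyl]acetic acid | COc1cc(OCc2ccccc2)c(CC(=O)O)cc1OC | intermediate
25 | 4-nitrophenyl 2-[2-(benzyloxy)-4,5-dimethoxyphenyl]acetate | COc1cc(OCc2ccccc2)c(CC(=O)Oc2ccc(cc2)[N+](=O)[O-])cc1OC | intermediate
26 | {4-(benzyloxy)-2-methoxy-6-[(R)-7-(benzyloxy)chroman-3-yl]phenyl}lithium | [Li]c1c(OC)cc(OCc2ccccc2)cc1[C@@H]1COc2cc(OCc3ccccc3)ccc2C1 | intermediate (not isolated)
27 | sodium 5-(benzyloxy)-2-formylphenolate | [Na+].[O-]c1cc(OCc2ccccc2)ccc1C=O | intermediate (not isolated)
28 | {4-(benzyloxy)-2-methoxy-6-[(R)-7-(benzyloxy)chroman-3-yl]phenyl}[4-(benzyloxy)-2-hydroxyphenyl]methanol, both carbinol epimers | OC(c1ccc(OCc2ccccc2)cc1O)c1c(OC)cc(OCc2ccccc2)cc1[C@@H]1COc2cc(OCc3ccccc3)ccc2C1 | intermediate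
29 | 5-(benzyloxy)-2-[{4-(benzyloxy)-2-methoxy-6-[(R)-7-(benzyloxy)chroman-3-yl]phenyl}(tosyl)methyl]phenol | Cc1ccc(cc1)S(=O)(=O)C(c1ccc(OCc2ccccc2)cc1O)c1c(OC)cc(OCc2ccccc2)cc1[C@@H]1COc2cc(OCc3ccccc3)ccc2C1 | intermediate (not isolated)
30 | 3-(benzyloxy)-6-{4-(benzyloxy)-2-methoxy-6-[(R)-7-(benzyloxy)chroman-3-yl]benzylidene}cyclohexa-2,4-dien-1-one | O=C1C=C(OCc2ccccc2)C=CC1=Cc1c(OC)cc(OCc2ccccc2)cc1[C@@H]1COc2cc(OCc3ccccc3)ccc2C1 | intermediate (not isolated)
31 | (3R,4S)-7-(benzyloxy)-3-[2-(benzyloxy)-4,5-dimethoxyphenyl]-4-{4-(benzyloxy)-2-methoxy-6-[(R)-7-(benzyloxy)chroman-3-yl]phenyl}chroman-2-one | COc1cc(OCc4ccccc4)c([C@@H]2C(=O)Oc3cc(OCc4ccccc4)ccc3[C@H]2c2c(OC)cc(OCc4ccccc4)cc2[C@@H]2COc3cc(OCc4ccccc4)ccc3C2)cc1OC | intermediate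
32 | (2R,3S)-3-[4-(benzyloxy)-2-hydroxyphenyl]-2-[2-(benzyloxy)-4,5-dimethoxyphenyl]-3-{4-(benzyloxy)-2-methoxy-6-[(R)-7-(benzyloxy)chroman-3-yl]phenyl}propan-1-ol | COc1cc(OCc4ccccc4)c([C@H](CO)[C@@H](c2ccc(OCc4ccccc4)cc2O)c2c(OC)cc(OCc4ccccc4)cc2[C@@H]2COc3cc(OCc4ccccc4)ccc3C2)cc1OC | intermediate
33 | (3R,4S)-7-(benzyloxy)-3-[2-(benzyloxy)-4,5-dimethoxyphenyl]-4-{4-(benzyloxy)-2-methoxy-6-[(R)-7-(benzyloxy)chroman-3-yl]phenyl}chromane | COc1cc(OCc4ccccc4)c([C@@H]2COc3cc(OCc4ccccc4)ccc3[C@H]2c2c(OC)cc(OCc4ccccc4)cc2[C@@H]2COc3cc(OCc4ccccc4)ccc3C2)cc1OC | intermediate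
34 | (3R,4S)-3-(2-hydroxy-4,5-dimethoxyphenyl)-4-{4-hydroxy-2-methoxy-6-[(R)-7-hydroxychroman-3-yl]phenyl}chroman-7-ol | COc1cc(O)c([C@@H]2COc3cc(O)ccc3[C@H]2c2c(OC)cc(O)cc2[C@@H]2COc3cc(O)ccc3C2)cc1OC | target

## Step count and least certain steps

Total: 22 steps. Longest linear sequence: 14 steps, from 6 to 34 (steps 5 to 13 and 18 to 22).

**Step 19 (key step).**
- *What may go wrong:* the Michael addition at the di-ortho-substituted methide carbon may be slow. The quinone methide could then dimerise, or 25 could enolise without the catalyst (loss of 4-nitrophenoxide to an aryl ketene) and react in a racemic background path. The face of C4 may also be poorly controlled, either through the wrong relative topicity or through a mismatch with C3'.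
- *First check:* because C3 follows C4 after the DBU treatment, the sense at C4, established on the first run, decides the catalyst enantiomer.
- *Fallback (auxiliary control in place of catalyst control, same two bonds):* it sets out from acid 24 and carbinol 28 and comes back at lactone 31. Acid 24 is converted, as in step 9, into (R)-4-benzyl-3-{2-[2-(benzyloxy)-4,5-dimethoxyphenyl]acetyl}oxazolidin-2-one F1. Its chlorotitanium enolate (TiCl4, i-Pr2NEt, CH2Cl2, −78 °C) is alkylated in the SN1 manner by the benzhydryl cation that further TiCl4 releases from sulfone 29, isolated this time from 28 and p-TolSO2H. The auxiliary shields one face of the chelated Z-enolate and fixes C3 as R, giving the open imide (R)-4-benzyl-3-{(2R,3S)-3-[4-(benzyloxy)-2-hydroxyphenyl]-2-[2-(benzyloxy)-4,5-dimethoxyphenyl]-3-{4-(benzyloxy)-2-methoxy-6-[(R)-7-(benzyloxy)chroman-3-yl]phenyl}propanoyl}oxazolidin-2-one F2. DBU in THF then lets the ring A phenoxide attack the imide carbonyl, which expels the oxazolidinone, closes the lactone and equilibrates C3, returning 31.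

**Step 7 (bromination).**
- *What may go wrong:* bromination ortho to the benzyloxy group (future D5) or between the two oxygens, or double bromination, because three ring positions are activated and the desired one is flanked on both sides.
- *Fallback (carbon handle placed by symmetry, then ipso-halogenation):* it sets out from 6 and comes back at 11, which the last stage of step 8 saponifies to 12. Vilsmeier formylation of 6 (POCl3, DMF) can only functionalise the equivalent positions beside the side chain or the crowded position between the hydroxyls, and should give methyl 2-(2-formyl-3,5-dihydroxyphenyl)acetate F3. The hydroxyl para to the formyl group is benzylated selectively (BnBr, NaHCO3, KI, MeCN) to methyl 2-[5-(benzyloxy)-2-formyl-3-hydroxyphenyl]acetate F4. The chelated hydroxyl is methylated (MeI, K2CO3, DMF) to methyl 2-[5-(benzyloxy)-2-formyl-3-methoxyphenyl]acetate F5. Pinnick oxidation (NaClO2, NaH2PO4, 2-methyl-2-butene) gives 4-(benzyloxy)-2-methoxy-6-(2-methoxy-2-oxoethyl)benzoic acid F6. Ipso-bromodecarboxylation of this electron-rich benzoic acid (Bu4NBr3, K3PO4, MeCN, heat) gives 11.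

**Step 10 (enolate benzylation).**
- *What may go wrong:* ionisation and self-condensation of the electron-rich benzylic bromide before it is captured, incomplete alkylation of the hindered ortho-bromoaryl enolate, and epimerisation of the product by proton exchange with unreacted enolate.
- *Fallback (condensation and catalytic asymmetric hydrogenation in place of auxiliary alkylation):* it sets out from acid 12 and aldehyde 2 and comes back at 19. Perkin condensation (Ac2O, Et3N, 110 °C) gives 7-(benzyloxy)-3-[5-(benzyloxy)-2-bromo-3-methoxyphenyl]-2H-chromen-2-one F7. Reduction with i-Bu2AlH at −78 °C gives the lactol 7-(benzyloxy)-3-[5-(benzyloxy)-2-bromo-3-methoxyphenyl]-2H-chromen-2-ol F8. Ionic reduction (Et3SiH, BF3·OEt2) gives 7-(benzyloxy)-3-[5-(benzyloxy)-2-bromo-3-methoxyphenyl]-2H-chromene F9. Hydrogenation of the trisubstituted C3'=C4' bond with a cationic iridium phosphine–oxazoline catalyst, [Ir(cod)(L)][B(C6H3(CF3)2)4] with L the ligand enantiomer that gives R, delivers 19.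

**Step 18 (aryllithium addition).**
- *What may go wrong:* slow addition of the di-ortho-substituted aryllithium to the phenoxide-deactivated aldehyde, with competing protonation of the aryllithium, and ionisation of the carbinol during purification.
- *Fallback (reversed polarity):* it sets out from 19 and comes back at 28. Aryllithium 26 is quenched with DMF to give (R)-4-(benzyloxy)-2-[7-(benzyloxy)chroman-3-yl]-6-methoxybenzaldehyde F10. The bromomagnesium phenoxide of commercial 3-(benzyloxy)phenol (EtMgBr, toluene/CH2Cl2) then adds to F10 through a chelated six-membered transition state at the ortho position para to its benzyloxy group (ortho-specific hydroxyalkylation of a magnesium phenoxide), giving 28.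

## Further compounds

F1 | step 19 | (R)-4-benzyl-3-{2-[2-(benzyloxy)-4,5-dimethoxyphenyl]acetyl}oxazolidin-2-one | COc1cc(OCc2ccccc2)c(CC(=O)N2C(=O)OC[C@H]2Cc2ccccc2)cc1OC
F2 | step 19 | (R)-4-benzyl-3-{(2R,3S)-3-[4-(benzyloxy)-2-hydroxyphenyl]-2-[2-(benzyloxy)-4,5-dimethoxyphenyl]-3-{4-(benzyloxy)-2-methoxy-6-[(R)-7-(benzyloxy)chroman-3-yl]phenyl}propanoyl}oxazolidin-2-one | COc1cc(OCc4ccccc4)c([C@H](C(=O)N2C(=O)OC[C@H]2Cc2ccccc2)[C@@H](c2ccc(OCc4ccccc4)cc2O)c2c(OC)cc(OCc4ccccc4)cc2[C@@H]2COc3cc(OCc4ccccc4)ccc3C2)cc1OC
F3 | step 7 | methyl 2-(2-formyl-3,5-dihydroxyphenyl)acetate | COC(=O)Cc1cc(O)cc(O)c1C=O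
F4 | step 7 | methyl 2-[5-(benzyloxy)-2-formyl-3-hydroxyphenyl]acetate | COC(=O)Cc1cc(OCc2ccccc2)cc(O)c1C=O
F5 | step 7 | methyl 2-[5-(benzyloxy)-2-formyl-3-methoxyphenyl]acetate | COC(=O)Cc1cc(OCc2ccccc2)cc(OC)c1C=O
F6 | step 7 | 4-(benzyloxy)-2-methoxy-6-(2-methoxy-2-oxoethyl)benzoic acid | COC(=O)Cc1cc(OCc2ccccc2)cc(OC)c1C(=O)O
F7 | step 10 | 7-(benzyloxy)-3-[5-(benzyloxy)-2-bromo-3-methoxyphenyl]-2H-chromen-2-one | O=C1Oc2cc(OCc3ccccc3)ccc2C=C1c1cc(OCc2ccccc2)cc(OC)c1Br
F8 | step 10 | 7-(benzyloxy)-3-[5-(benzyloxy)-2-bromo-3-methoxyphenyl]-2H-chromen-2-ol | OC1Oc2cc(OCc3ccccc3)ccc2C=C1c1cc(OCc2ccccc2)cc(OC)c1Br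
F9 | step 10 | 7-(benzyloxy)-3-[5-(benzyloxy)-2-bromo-3-methoxyphenyl]-2H-chromene | COc1cc(OCc2ccccc2)cc(C2=Cc3ccc(OCc4ccccc4)cc3OC2)c1Br
F10 | step 18 | (R)-4-(benzyloxy)-2-[7-(benzyloxy)chroman-3-yl]-6-methoxybenzaldehyde | O=Cc1c(OC)cc(OCc2ccccc2)cc1[C@@H]1COc2cc(OCc3ccccc3)ccc2C1
A1 | alternative 1 | 1-[4-(benzyloxy)-2-(methoxymethoxy)phenyl]-3-[(R)-7-(benzyloxy)chroman-3-yl]prop-2-yn-1-one | COCOc1cc(OCc2ccccc2)ccc1C(=O)C#C[C@@H]1COc2cc(OCc3ccccc3)ccc2C1
A2 | alternative 1 | 1,1-dimethoxy-3-(trimethylsilyloxy)buta-1,3-diene | COC(OC)=CC(=C)O[Si](C)(C)C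
A3 | alternative 1 | [4-(benzyloxy)-2-(methoxymethoxy)phenyl]{4-hydroxy-2-methoxy-6-[(R)-7-(benzyloxy)chroman-3-yl]phenyl}methanone | COCOc1cc(OCc2ccccc2)ccc1C(=O)c1c(OC)cc(O)cc1[C@@H]1COc2cc(OCc3ccccc3)ccc2C1
A4 | alternative 2 | 5-(benzyloxy)-3-methoxy-2-(trimethylsilyl)phenyl trifluoromethanesulfonate | COc1cc(OCc2ccccc2)cc(OS(=O)(=O)C(F)(F)F)c1[Si](C)(C)C
A5 | alternative 2 | methyl 3-[4-(benzyloxy)-2-(methoxymethoxy)phenyl]-3-oxopropanoate | COCOc1cc(OCc2ccccc2)ccc1C(=O)CC(=O)OC
A6 | alternative 2 | methyl 2-{5-(benzyloxy)-2-[4-(benzyloxy)-2-(methoxymethoxy)benzoyl]-3-methoxyphenyl}acetate | COC(=O)Cc1cc(OCc2ccccc2)cc(OC)c1C(=O)c1ccc(OCc2ccccc2)cc1OCOC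
A7 | alternative 3 | pentacarbonyl(1,2-dimethoxyprop-2-en-1-ylidene)chromium, (CO)5Cr=C(OMe)C(OMe)=CH2 | COC(=C)C(OC)=[Cr](=C=O)(=C=O)(=C=O)(=C=O)=C=O
A8 | alternative 3 | (3R,4S)-7-(benzyloxy)-4-{4-(benzyloxy)-2-methoxy-6-[(R)-7-(benzyloxy)chroman-3-yl]phenyl}-3-ethynylchromane | C#C[C@@H]1COc2cc(OCc3ccccc3)ccc2[C@H]1c1c(OC)cc(OCc3ccccc3)cc1[C@@H]1COc2cc(OCc3ccccc3)ccc2C1
A9 | alternative 3 | 2-[(3R,4S)-7-(benzyloxy)-4-{4-(benzyloxy)-2-methoxy-6-[(R)-7-(benzyloxy)chroman-3-yl]phenyl}chroman-3-yl]-4,5-dimethoxyphenol | COc1cc(O)c([C@@H]2COc3cc(OCc4ccccc4)ccc3[C@H]2c2c(OC)cc(OCc4ccccc4)cc2[C@@H]2COc3cc(OCc4ccccc4)ccc3C2)cc1OC
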